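**Strategy.** Ring A, the O-methylated ring, is taken apart into a triisopropylsilyl ynol ether that already carries the isobutyl-bearing methine stereocentre and MOM-protected ring B, and racemic 3-methoxy-4-prenylcyclobutenone. One thermal benzannulation joins them and delivers ring A with its substituents in the order the target requires: the methine-bearing carbon flanked by two oxygenated carbons (one OH, one OSi), the methoxy carbon para to it, the prenyl carbon between OMe and the free OH, and one CH left for the ring A acetyl group. The stereocentre is set earlier by sparteine-controlled lithiation–borylation and moved from boron to the alkyne; both acetyl groups follow by a double ortho-lithiation.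

Key step: step 12

Remark: the spatial arrangement at the methine is fixed in step 5 and never changes afterwards; the R/S letter switches between some intermediates only because the CIP ranking of the attached groups changes (the SMILES strings define the geometry).

Abbreviations: MOM = methoxymethyl; Cb = N,N-diisopropylcarbamoyl; pin = pinacolato; TIPS = triisopropylsilyl; ArB = 2,4,6-tris(methoxymethoxy)-3-(3-methylbut-2-en-1-yl)phenyl.

**Route**

Step 1
Reactants: 1 phloroglucinol
Product: 2 1,3,5-tris(methoxymethoxy)benzene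
Conditions: NaH, MOMCl, DMF, 0 °C → rt
Reagents that add atoms: chloromethyl methyl ether, COCCl
Why: Williamson etherification of the triphenoxide installs three MOM ethers that later act as ortho-directing groups and are removed together under mild acid.

Step 2
Reactants: 2 1,3,5-tris(methoxymethoxy)benzene
Product: 4 1,3,5-tris(methoxymethoxy)-2-(3-methylbut-2-en-1-yl)benzene, via aryllithium 3 (not isolated)
Conditions: n-BuLi, THF, 0 °C; then CuI (10 mol %), prenyl bromide, –78 °C → rt
Reagents that add atoms: 1-bromo-3-methylbut-2-ene, CC(C)=CCBr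
Why: Directed ortho-lithiation between two MOM ethers followed by copper-catalysed SN2 allylation places the prenyl group on a ring carbon flanked by two oxygens, and since the three ring hydrogens of 2 are equivalent no regiochemical question arises.

Step 3
Reactants: 4 1,3,5-tris(methoxymethoxy)-2-(3-methylbut-2-en-1-yl)benzene
Product: 6 2-ArB-4,4,5,5-tetramethyl-1,3,2-dioxaborolane (ArB–Bpin), via aryllithium 5 (not isolated)
Conditions: n-BuLi, THF, 0 °C; then i-PrOBpin, –78 °C → rt; H2O
Reagents that add atoms: 2-isopropoxy-4,4,5,5-tetramethyl-1,3,2-dioxaborolane, CC(C)OB1OC(C)(C)C(C)(C)O1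
Why: A second directed ortho-lithiation can only take one of the two equivalent remaining ring hydrogens, each flanked by two MOM ethers, and electrophilic borylation of the aryllithium gives the pinacol boronic ester.

Step 4
Reactants: 7 3-methylbutan-1-ol
Product: 8 3-methylbutyl N,N-diisopropylcarbamate
Conditions: i-Pr2NCOCl, Et3N, CH2Cl2, reflux
Reagents that add atoms: N,N-diisopropylcarbamoyl chloride, CC(C)N(C(C)C)C(=O)Cl
Why: O-Carbamoylation (acyl substitution) of the primary alcohol gives the hindered carbamate that directs and stabilises alpha-lithiation.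

Step 5
Reactants: 8 3-methylbutyl N,N-diisopropylcarbamate; 6 ArB–Bpin
Product: 11 2-[(1R)-3-methyl-1-ArB-butyl]-4,4,5,5-tetramethyl-1,3,2-dioxaborolane, via lithiated carbamate 9 (not isolated), via boronate complex 10 (not isolated)
Conditions: s-BuLi, (–)-sparteine, Et2O, –78 °C, 5 h; then 6 in Et2O, –78 °C, 2 h; then 35 °C, 16 h
Reagents that add atoms: none
Why: Lithiation–borylation: sparteine-bound s-BuLi removes the pro-S alpha-hydrogen, the configurationally stable (S)-carbenoid adds to boron with retention, and 1,2-metallate rearrangement of the electron-rich aryl group with anti-periplanar loss of the carbamate inverts that carbon, which sets the benzylic stereocentre of 11 as R.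

Step 6
Reactants: 12 tetrahydrofuran
Product: 14 ethenyl N,N-diisopropylcarbamate, via lithium ethenolate 13 (not isolated)
Conditions: n-BuLi, THF, 0 °C → rt, 16 h; then i-Pr2NCOCl, DMPU, 0 °C → rt
Reagents that add atoms: N,N-diisopropylcarbamoyl chloride, CC(C)N(C(C)C)C(=O)Cl
Why: Cycloreversion of alpha-lithiated tetrahydrofuran gives ethene and the lithium enolate of acetaldehyde, whose O-acylation by the carbamoyl chloride is an established preparation of this vinyl carbamate.

Step 7
Reactants: 11 (R)-benzylic boronic ester; 14 ethenyl N,N-diisopropylcarbamate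
Product: 18 (3R)-5-methyl-3-ArB-hex-1-en-2-yl N,N-diisopropylcarbamate, via lithiated vinyl carbamate 15 (not isolated), via boronate complex 16 (not isolated), via iodo boronic ester 17 (not isolated)
Conditions: 14 and LiN(i-Pr)2 (2 equiv each), THF, –78 °C; add 11, –78 → –40 °C; I2, MeOH, –78 °C; NaOMe, MeOH, → rt; aq. Na2S2O3
Reagents that add atoms: none
Why: Zweifel olefination: the alpha-lithiated vinyl carbamate adds to boron, iodine activates the alkene for stereoretentive 1,2-migration of the benzylic carbon, and methoxide-induced anti-elimination of boron and iodide gives the 1,1-disubstituted alkene with the stereocentre unchanged in space.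

Step 8
Reactants: 18 (3R)-alkenyl carbamate
Product: 21 triisopropyl{[(3S)-5-methyl-3-ArB-hex-1-yn-1-yl]oxy}silane, via lithium acetylide 19 (not isolated), via lithium ynolate 20 (not isolated)
Conditions: LiN(i-Pr)2 (2.3 equiv), THF, –78 → 0 °C; then LiOOt-Bu [premade from t-BuOOH (1.5 equiv) and LiN(SiMe3)2 (1.5 equiv), THF, –78 °C], –78 → 0 °C; then TIPSOTf (2.5 equiv), –78 → 0 °C; aq. NaHCO3, pentane; Et3N-deactivated silica
Reagents that add atoms: tert-butyl hydroperoxide, CC(C)(C)OO; triisopropylsilyl trifluoromethanesulfonate, CC(C)[Si](OS(=O)(=O)C(F)(F)F)(C(C)C)C(C)C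
Why: Base-induced beta-elimination of the carbamate from the alkenyl carbamate gives the lithium acetylide directly, and this anion, whose charge shields the propargylic hydrogen from the small excess of amide base, is not protonated but oxygenated in the same flask by lithium tert-butyl peroxide (electrophilic oxygenation of an acetylide to the ynolate) and then O-silylated by the hard, bulky silyl triflate to a triisopropylsilyl ynol ether robust enough to purify and to heat.

Step 9
Reactants: 22 chloroacetaldehyde dimethyl acetal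
Product: 24 methoxyethyne, via sodium methoxyethynide 23 (not isolated)
Conditions: NaNH2 (3 equiv), liquid NH3, –33 °C; then cold sat. aq. NaCl, –70 °C; distilled into cold Et2O
Reagents that add atoms: none
Why: Double dehydro-elimination (methanol, then hydrogen chloride) from the chloroacetal with sodium amide is the standard route to alkoxyethynes, the third equivalent of base holding the product as its sodium acetylide until the quench.

Step 10
Reactants: 25 5-methylhex-4-enoic acid
Product: 26 5-methylhex-4-enoyl chloride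
Conditions: (COCl)2, cat. DMF, CH2Cl2, 0 °C → rt
Reagents that add atoms: oxalyl chloride, ClC(=O)C(=O)Cl
Why: Acyl chloride formation through Vilsmeier-type activation is mild enough to leave the trisubstituted alkene untouched.

Step 11
Reactants: 26 5-methylhex-4-enoyl chloride; 24 methoxyethyne
Product: 28 3-methoxy-4-(3-methylbut-2-en-1-yl)cyclobut-2-en-1-one (racemic), via prenylketene 27 (not isolated)
Conditions: 24 (3 equiv), Et3N, Et2O, 0 °C → rt, slow addition of 26
Reagents that add atoms: none
Why: Dehydrochlorination gives prenylketene, which undergoes ketene–alkyne [2+2] cycloaddition in which the alkyne carbon beta to oxygen bonds to the ketene carbonyl carbon, giving the 3-alkoxycyclobutenone; its sp3 stereocentre forms racemic and disappears in step 12.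

Step 12
Reactants: 21 (3S)-siloxyalkyne; 28 3-methoxy-4-prenylcyclobut-2-en-1-one
Product: 33 5-methoxy-2-[(1R)-3-methyl-1-ArB-butyl]-6-(3-methylbut-2-en-1-yl)-3-[(triisopropylsilyl)oxy]phenol, via vinylketene 29 (not isolated), via vinylcyclobutenone 30 (not isolated), via dienylketene 31 (not isolated), via cyclohexadienone 32 (not isolated)
Conditions: 28 (1.5 equiv), toluene, 80 °C then 110 °C, sealed tube, argon
Reagents that add atoms: none
Why: Danheiser benzannulation: on heating, 28 opens reversibly by 4π-electrocyclic cleavage to vinylketene 29, whose ketene C=C adds [2+2] to the electron-rich ynol ether to give 2-vinylcyclobutenone 30; this reopens to dienylketene 31, which closes by thermal disrotatory 6π-electrocyclisation (the ketene carbon bonding to the prenyl-bearing diene terminus, the mode by which the six-membered ring A is closed) to cyclohexadienone 32, and enolisation gives the phenol. The closest known reaction type is the benzannulation of cyclobutenones with 1-siloxyalkynes to resorcinol mono-silyl ethers; a 3-methoxy group on the ketene partner and a branched propargylic carbon on the alkyne make this a demanding member of that class. The one selectivity needed is the orientation of the ketene–alkyne cycloaddition, and the substrate secures it through the polarisation of the ynol ether: the alkyne carbon beta to oxygen, which carries the methine, is the nucleophile and bonds to the ketene carbonyl carbon, so this carbon ends between C–OH and C–OSi, the methoxy carbon para to it and the prenyl carbon beside the free hydroxyl. No stereocentre is formed: the sp3 carbon of 28 becomes aromatic, and the methine, which carries no acidifying group and meets neither acid nor base, keeps its configuration. Because 28 releases the ketene slowly and reversibly, its stationary concentration stays low and dimerisation should not outrun the slower addition to the hindered alkyne.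

Step 13
Reactants: 33 ring A phenol silyl ether
Product: 34 5-methoxy-2-[(1S)-3-methyl-1-ArB-butyl]-4-(3-methylbut-2-en-1-yl)benzene-1,3-diol
Conditions: Bu4NF, AcOH, THF, 0 °C
Reagents that add atoms: none
Why: Fluoride-mediated desilylation cleaves the aryl silyl ether selectively while MOM ethers and alkenes are inert, and the acetic acid buffer keeps the electron-rich resorcinol from standing as its air-sensitive phenoxide.

Step 14
Reactants: 34 ring A diol
Product: 35 1-methoxy-3,5-bis(methoxymethoxy)-4-[(1S)-3-methyl-1-ArB-butyl]-2-(3-methylbut-2-en-1-yl)benzene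
Conditions: NaH, MOMCl, DMF, 0 °C → rt
Reagents that add atoms: chloromethyl methyl ether, COCCl
Why: Williamson etherification turns both ring A hydroxyls into MOM ethers, so that the last ring A hydrogen lies between OMe and OMOM and can be lithiated, which a bulky silyl ether (poor director, prone to O-to-C silyl shift once ortho-lithiated) would not permit.

Step 15
Reactants: 35 penta-MOM diarylmethane
Product: 38 1-[3-{(1S)-1-[3-acetyl-2,4,6-tris(methoxymethoxy)-5-(3-methylbut-2-en-1-yl)phenyl]-3-methylbutyl}-6-methoxy-2,4-bis(methoxymethoxy)-5-(3-methylbut-2-en-1-yl)phenyl]ethan-1-one, via dilithio species 36 (not isolated), via bis-adduct 37 (not isolated)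
Conditions: n-BuLi (2.5 equiv), THF, 0 °C; then MeC(O)N(OMe)Me, –78 → 0 °C; H2O
Reagents that add atoms: N-methoxy-N-methylacetamide, CC(=O)N(C)OC
Why: Double directed ortho-lithiation and Weinreb ketone synthesis: each ring has exactly one hydrogen left, each flanked by two coordinating ether oxygens, so kinetic ring deprotonation should outrun removal of the shielded diarylmethine or prenyl CH2 hydrogens, and the chelated tetrahedral adducts stop the acylation at the ketone stage.

Step 16
Reactants: 38 bis-acetyl penta-MOM ether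
Product: 39 1-[3-{(1R)-1-[3-acetyl-2,4,6-trihydroxy-5-(3-methylbut-2-en-1-yl)phenyl]-3-methylbutyl}-2,4-dihydroxy-6-methoxy-5-(3-methylbut-2-en-1-yl)phenyl]ethan-1-one (target)
Conditions: HCl (3 M aq.), MeOH, rt
Reagents that add atoms: none
Why: Acid-catalysed transacetalisation to methanol removes all five MOM groups, and dilute acid at room temperature is chosen because stronger acid could cyclise the ortho-prenyl phenols to chromans or ionise the diarylmethine, which the two acetyl groups already disfavour by lowering ring basicity.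

**Compound list**

1 | phloroglucinol | Oc1cc(O)cc(O)c1 | starting material
2 | 1,3,5-tris(methoxymethoxy)benzene | COCOc1cc(OCOC)cc(OCOC)c1 | intermediate
3 | 2,4,6-tris(methoxymethoxy)phenyllithium | [Li]c1c(OCOC)cc(OCOC)cc1OCOC | intermediate
4 | 1,3,5-tris(methoxymethoxy)-2-(3-methylbut-2-en-1-yl)benzene | COCOc1cc(OCOC)c(CC=C(C)C)c(OCOC)c1 | intermediate
5 | ArB-lithium | [Li]c1c(OCOC)c(CC=C(C)C)c(OCOC)cc1OCOC | intermediate
6 | 2-ArB-4,4,5,5-tetramethyl-1,3,2-dioxaborolane | CC1(C)OB(OC1(C)C)c1c(OCOC)c(CC=C(C)C)c(OCOC)cc1OCOC | intermediate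
7 | 3-methylbutan-1-ol | CC(C)CCO | starting material
8 | 3-methylbutyl N,N-diisopropylcarbamate | CC(C)CCOC(=O)N(C(C)C)C(C)C | intermediate
9 | (1S)-1-lithio-3-methylbutyl N,N-diisopropylcarbamate (sparteine complex) | CC(C)C[C@H]([Li])OC(=O)N(C(C)C)C(C)C | intermediate
10 | lithium boronate complex of 9 and 6 (S at the carbamate-bearing carbon) | [Li+].CC(C)C[C@@H](OC(=O)N(C(C)C)C(C)C)[B-]1(OC(C)(C)C(C)(C)O1)c1c(OCOC)c(CC=C(C)C)c(OCOC)cc1OCOC | intermediate
11 | 2-[(1R)-3-methyl-1-ArB-butyl]-4,4,5,5-tetramethyl-1,3,2-dioxaborolane | CC1(C)OB(OC1(C)C)[C@H](CC(C)C)c1c(OCOC)c(CC=C(C)C)c(OCOC)cc1OCOC | intermediate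
12 | tetrahydrofuran | C1CCOC1 | starting material
13 | lithium ethenolate | [Li]OC=C | intermediate
14 | ethenyl N,N-diisopropylcarbamate | C=COC(=O)N(C(C)C)C(C)C | intermediate
15 | 1-lithioethenyl N,N-diisopropylcarbamate | [Li]C(=C)OC(=O)N(C(C)C)C(C)C | intermediate
16 | lithium boronate complex of 15 and 11 (R at the benzylic carbon) | [Li+].C=C(OC(=O)N(C(C)C)C(C)C)[B-]1(OC(C)(C)C(C)(C)O1)[C@H](CC(C)C)c1c(OCOC)c(CC=C(C)C)c(OCOC)cc1OCOC | intermediate
17 | (3R)-1-iodo-5-methyl-2-(pinacolatoboryl)-3-ArB-hexan-2-yl N,N-diisopropylcarbamate (either configuration at C2) | ICC(OC(=O)N(C(C)C)C(C)C)(B1OC(C)(C)C(C)(C)O1)[C@H](CC(C)C)c1c(OCOC)c(CC=C(C)C)c(OCOC)cc1OCOC | intermediate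
18 | (3R)-5-methyl-3-ArB-hex-1-en-2-yl N,N-diisopropylcarbamate | C=C(OC(=O)N(C(C)C)C(C)C)[C@H](CC(C)C)c1c(OCOC)c(CC=C(C)C)c(OCOC)cc1OCOC | intermediate
19 | lithium (3S)-5-methyl-3-ArB-hex-1-yn-1-ide | [Li]C#C[C@H](CC(C)C)c1c(OCOC)c(CC=C(C)C)c(OCOC)cc1OCOC | intermediate
20 | lithium (3S)-5-methyl-3-ArB-hex-1-yn-1-olate | [Li]OC#C[C@H](CC(C)C)c1c(OCOC)c(CC=C(C)C)c(OCOC)cc1OCOC | intermediate
21 | triisopropyl{[(3S)-5-methyl-3-ArB-hex-1-yn-1-yl]oxy}silane | CC(C)[Si](OC#C[C@H](CC(C)C)c1c(OCOC)c(CC=C(C)C)c(OCOC)cc1OCOC)(C(C)C)C(C)C | intermediate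
22 | chloroacetaldehyde dimethyl acetal | COC(CCl)OC | starting material
23 | sodium methoxyethynide | [Na]C#COC | intermediate
24 | methoxyethyne | C#COC | intermediate
25 | 5-methylhex-4-enoic acid | CC(C)=CCCC(=O)O | starting material
26 | 5-methylhex-4-enoyl chloride | CC(C)=CCCC(=O)Cl | intermediate
27 | 5-methylhexa-1,4-dien-1-one (prenylketene) | CC(C)=CCC=C=O | intermediate
28 | 3-methoxy-4-(3-methylbut-2-en-1-yl)cyclobut-2-en-1-one (racemic) | O=C1C=C(OC)C1CC=C(C)C | intermediate
29 | (3Z)-3-methoxy-7-methylocta-1,3,6-trien-1-one | O=C=C/C(OC)=C/CC=C(C)C | intermediate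
30 | 4-[(1Z)-1-methoxy-5-methylhexa-1,4-dien-1-yl]-2-[(1R)-3-methyl-1-ArB-butyl]-3-[(triisopropylsilyl)oxy]cyclobut-2-en-1-one (both epimers at C4) | O=C1C([C@H](CC(C)C)c2c(OCOC)c(CC=C(C)C)c(OCOC)cc2OCOC)=C(O[Si](C(C)C)(C(C)C)C(C)C)C1/C(OC)=C/CC=C(C)C | intermediate
31 | (3E,5Z)-5-methoxy-9-methyl-2-[(1R)-3-methyl-1-ArB-butyl]-3-[(triisopropylsilyl)oxy]deca-1,3,5,8-tetraen-1-one | O=C=C([C@H](CC(C)C)c1c(OCOC)c(CC=C(C)C)c(OCOC)cc1OCOC)/C(O[Si](C(C)C)(C(C)C)C(C)C)=C\C(OC)=C\CC=C(C)C | intermediate
32 | 5-methoxy-2-[(1R)-3-methyl-1-ArB-butyl]-6-(3-methylbut-2-en-1-yl)-3-[(triisopropylsilyl)oxy]cyclohexa-2,4-dien-1-one (both epimers at C6) | O=C1C([C@H](CC(C)C)c2c(OCOC)c(CC=C(C)C)c(OCOC)cc2OCOC)=C(O[Si](C(C)C)(C(C)C)C(C)C)C=C(OC)C1CC=C(C)C | intermediate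
33 | 5-methoxy-2-[(1R)-3-methyl-1-ArB-butyl]-6-(3-methylbut-2-en-1-yl)-3-[(triisopropylsilyl)oxy]phenol | COc1c(CC=C(C)C)c(O)c([C@H](CC(C)C)c2c(OCOC)c(CC=C(C)C)c(OCOC)cc2OCOC)c(O[Si](C(C)C)(C(C)C)C(C)C)c1 | intermediate
34 | 5-methoxy-2-[(1S)-3-methyl-1-ArB-butyl]-4-(3-methylbut-2-en-1-yl)benzene-1,3-diol | COc1c(CC=C(C)C)c(O)c([C@H](CC(C)C)c2c(OCOC)c(CC=C(C)C)c(OCOC)cc2OCOC)c(O)c1 | intermediate
35 | 1-methoxy-3,5-bis(methoxymethoxy)-4-[(1S)-3-methyl-1-ArB-butyl]-2-(3-methylbut-2-en-1-yl)benzene | COc1c(CC=C(C)C)c(OCOC)c([C@H](CC(C)C)c2c(OCOC)c(CC=C(C)C)c(OCOC)cc2OCOC)c(OCOC)c1 | intermediate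
36 | dilithio derivative of 35 (lithium at the one free carbon of each ring) | COc1c(CC=C(C)C)c(OCOC)c([C@H](CC(C)C)c2c(OCOC)c(CC=C(C)C)c(OCOC)c([Li])c2OCOC)c(OCOC)c1[Li] | intermediate
37 | bis(lithium N-methoxy-N-methyl hemiaminal) adduct of 36 | COc1c(CC=C(C)C)c(OCOC)c([C@H](CC(C)C)c2c(OCOC)c(CC=C(C)C)c(OCOC)c(C(C)(O[Li])N(C)OC)c2OCOC)c(OCOC)c1C(C)(O[Li])N(C)OC | intermediate
38 | 1-[3-{(1S)-1-[3-acetyl-2,4,6-tris(methoxymethoxy)-5-(3-methylbut-2-en-1-yl)phenyl]-3-methylbutyl}-6-methoxy-2,4-bis(methoxymethoxy)-5-(3-methylbut-2-en-1-yl)phenyl]ethan-1-one | COc1c(CC=C(C)C)c(OCOC)c([C@H](CC(C)C)c2c(OCOC)c(CC=C(C)C)c(OCOC)c(C(C)=O)c2OCOC)c(OCOC)c1C(C)=O | intermediate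
39 | 1-[3-{(1R)-1-[3-acetyl-2,4,6-trihydroxy-5-(3-methylbut-2-en-1-yl)phenyl]-3-methylbutyl}-2,4-dihydroxy-6-methoxy-5-(3-methylbut-2-en-1-yl)phenyl]ethan-1-one | COc1c(CC=C(C)C)c(O)c([C@H](CC(C)C)c2c(O)c(CC=C(C)C)c(O)c(C(C)=O)c2O)c(O)c1C(C)=O | target

**Totals**

Total step count: 16. Longest linear sequence: 11 steps (steps 1, 2, 3, 5, 7, 8, 12, 13, 14, 15, 16).

**Steps most likely to fail**

Step 12. The bimolecular ketene–alkyne cycloaddition to the branched ynol ether may be too slow at the temperature needed to open 28, so that the ynol ether isomerises or decomposes on prolonged heating before it is consumed. The fallback separates the cycloaddition from the heating by making the same vinylketene at room temperature from an acyclic acid chloride. Methyl acetoacetate is converted to its dianion (NaH, then n-BuLi, THF, 0 °C) and alkylated at the terminal carbon with prenyl bromide to give methyl 7-methyl-3-oxooct-6-enoate F1. Trimethyl orthoformate with catalytic H2SO4 in methanol gives methyl (2E)-3-methoxy-7-methylocta-2,6-dienoate F2. LiOH in aqueous THF gives (2E)-3-methoxy-7-methylocta-2,6-dienoic acid F3, and oxalyl chloride gives (2E)-3-methoxy-7-methylocta-2,6-dienoyl chloride F4. Slow addition of F4 to 21 and Et3N in CH2Cl2 at room temperature should generate vinylketene 29 by 1,4-dehydrochlorination in the presence of concentrated alkyne, and [2+2] cycloaddition should give 30. Compound 30 is then heated alone in toluene to run the two electrocyclic steps. The fallback sets out from 21 and returns at 33.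

Step 5. The sparteine-bound carbenoid may fail to reach a boron atom shielded by two ortho MOM ethers, or the ate complex may revert before the aryl group migrates. The fallback reverses which partner carries boron. Lithiated carbamate 9 is trapped with the unhindered i-PrOBpin to give (1S)-3-methyl-1-(4,4,5,5-tetramethyl-1,3,2-dioxaborolan-2-yl)butyl N,N-diisopropylcarbamate F5, which is isolated. Aryllithium 5 (from 4 and n-BuLi, THF, 0 °C) is then added to F5 at –78 °C without any diamine, which should form the same ate complex 10, and warming should give 11 by the same invertive 1,2-migration. The fallback sets out from 8 (through 9) and 4 (through 5) and returns at 11.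

Step 7. Ate-complex formation at the congested secondary boron may stay incomplete, or iodine may attack the prenyl alkene or the electron-rich ring faster than it triggers migration. The fallback avoids the bulky nucleophile, the oxidant and the carbamate elimination of step 8. Compound 11 is homologated with chloromethyllithium made in its presence (BrCH2Cl, n-BuLi, THF, –78 °C → rt; Matteson homologation, stereoretentive) to 4,4,5,5-tetramethyl-2-[(2R)-4-methyl-2-ArB-pentyl]-1,3,2-dioxaborolane F6. Oxidation with NaBO3·4H2O in aqueous THF gives (2R)-4-methyl-2-ArB-pentan-1-ol F7, and Dess–Martin periodinane buffered with NaHCO3 gives (2R)-4-methyl-2-ArB-pentanal F8. Corey–Fuchs olefination (CBr4, PPh3, CH2Cl2, 0 °C), which keeps the epimerisable aldehyde away from base, gives 2-[(3S)-1,1-dibromo-5-methylhex-1-en-3-yl]-1,3,5-tris(methoxymethoxy)-4-(3-methylbut-2-en-1-yl)benzene F9. Treatment with n-BuLi (2.1 equiv, THF, –78 °C) should give lithium acetylide 19, to which lithium tert-butyl peroxide and then TIPSOTf are added in the same flask as in step 8. The fallback sets out from 11 and returns at 19, which is carried on to 21 without isolation.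

**Further compounds**

F1 | step 12 | methyl 7-methyl-3-oxooct-6-enoate | COC(=O)CC(=O)CCC=C(C)C
F2 | step 12 | methyl (2E)-3-methoxy-7-methylocta-2,6-dienoate | COC(=O)/C=C(/OC)CCC=C(C)C
F3 | step 12 | (2E)-3-methoxy-7-methylocta-2,6-dienoic acid | OC(=O)/C=C(/OC)CCC=C(C)C
F4 | step 12 | (2E)-3-methoxy-7-methylocta-2,6-dienoyl chloride | ClC(=O)/C=C(/OC)CCC=C(C)C
F5 | step 5 | (1S)-3-methyl-1-(4,4,5,5-tetramethyl-1,3,2-dioxaborolan-2-yl)butyl N,N-diisopropylcarbamate | CC(C)C[C@@H](OC(=O)N(C(C)C)C(C)C)B1OC(C)(C)C(C)(C)O1
F6 | step 7 | 4,4,5,5-tetramethyl-2-[(2R)-4-methyl-2-ArB-pentyl]-1,3,2-dioxaborolane | CC1(C)OB(OC1(C)C)C[C@H](CC(C)C)c1c(OCOC)c(CC=C(C)C)c(OCOC)cc1OCOC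
F7 | step 7 | (2R)-4-methyl-2-ArB-pentan-1-ol | OC[C@H](CC(C)C)c1c(OCOC)c(CC=C(C)C)c(OCOC)cc1OCOC
F8 | step 7 | (2R)-4-methyl-2-ArB-pentanal | O=C[C@H](CC(C)C)c1c(OCOC)c(CC=C(C)C)c(OCOC)cc1OCOC
F9 | step 7 | 2-[(3S)-1,1-dibromo-5-methylhex-1-en-3-yl]-1,3,5-tris(methoxymethoxy)-4-(3-methylbut-2-en-1-yl)benzene | BrC(Br)=C[C@H](CC(C)C)c1c(OCOC)c(CC=C(C)C)c(OCOC)cc1OCOC
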